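(All runs were computed for substances that don't exist; the scatter is artificial.)

In a one-step world you charge, wait, and the yield tells you how far that step has run. Here you read two products, target and isomer of the product, so you need a ladder of clocks, read from Thursday's run.

| flask | substrate | remark | time |
|---|---|---|---|
| Thursday's | 21 mM | run made earlier |  |
| midnight | 12 mM |  | 30 min |
| dawn | 19 mM |  | 10 min |

- Thursday's (time / min: target / %, isomer of the product / %, substrate / %): 0.500: 20.8, 27.2, 14.9; 1.50: 49.4, 27.3, 2.3; 3.00: 58.1, 24.1, 0.5; 4.00: 59.6, 24.4, 0.7; 6.00: 59.3, 24.9, 0.1

(standard deviation of a reading: 0.3 percentage points)

- the numbers in the tables scatter by 0.3 percentage points (one standard deviation)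
- in a conversion other conformer counts as not yet reacted

* which one finishes higher in share of target in all that became target or isomer of the product ("neither" within 2 percentage points) (midnight / dawn / neither)
* share of target in all that became target or isomer of the product, midnight
* share of target in all that became target or isomer of the product, dawn

First rung: in Thursday's run, substrate falls from 14.9 % at 0.500 min to 2.3 % at 1.50 min, a read half-life of 0.371 min. Isomer of the product is ahead at that first reading, 27.2 % against 20.8 % target.

Second rung: by 3.00 min Thursday's isomer has dropped 3.2 percentage points, against a scatter of 0.3 points, while target climbs. I read that as isomer returning to target, an exchange between the two.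

Last rung: from 3.00 min to 6.00 min, Thursday's target still moves from 58.1 % to 59.3 %, but its ratio to isomer of the product holds, so replace that ratio by its mean. The plateau share is target over target plus isomer of the product, summed over those readings: 70.7 %. Check the error: singly, the readings give 70.7 %, 71.0 % and 70.4 %, tight against the margin of 2 points.

A first-order exchange, once at equilibrium, has a ratio independent of the charge, which is thermodynamic rather than kinetic control. Midnight's 30 min and dawn's 10 min both outlast 3.00 min. So my reckoning, resting on one run, puts both flasks at the plateau share: neither. The forecast differs, with 80 % for midnight, 72.5 % for dawn and midnight as the answer: “Both runs last long enough to finish, so midnight ends higher”.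

The simulation gives 70.6 % at midnight and 70.6 % at dawn, so neither.

    substrate ⇌ other conformer (K = 1.65, k = 1.41 s⁻¹)
    substrate → target (k = 0.00828 s⁻¹)
    other conformer → isomer of the product (k = 0.0354 s⁻¹)
    target ⇌ isomer of the product (K = 0.417, k = 0.0145 s⁻¹)
    2 substrate → homo dimer (k = 1.49 M⁻¹ s⁻¹)

At midnight, target and isomer of the product relax by their exchange step alone, both ways together, with a half-life of 0.234 min, short against 30 min. Use the plateau share at dawn: 25.1 % isomer of the product implies 60.6 % target, and dawn holds 60.2 %.

Take a neighbour of midnight charged with 30 mM, held for the same 30 min: the plateau share says 70.7 %. The computed flask gives 70.6 %, with 55.7 % target and 21.0 % homo dimer, where each homo dimer counts as two substrate.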